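## Retrosynthetic overview

1. Last bond: the amide, made from acid 14 (21 non-hydrogen atoms) and amino diol enone 37 (18 non-hydrogen atoms as the free amine).
2. Acid 14: the (E)-C4=C5 alkene by Johnson–Claisen rearrangement of allylic alcohol 12; the C7 ether centre by RuCl2[(R)-BINAP] hydrogenation of β-keto ester 8; the C9 methyl centre from (S)-β-butyrolactone 2 opened by a heptyl Grignard reagent.
3. Amine 37: the ring-to-side-chain bond by adding the ketal-masked 2-lithioenone 33 to Weinreb amide 17 of O-methyl-D-serine; the anti amino alcohol by chelation-controlled reduction of ketone 35.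
4. Ring: the cyclohexenone is the only ring. It is closed once, by ring-closing metathesis of dienone 29 (step 16), before either fragment union; its two stereocentres come from a (Z)-crotylboration of aldehyde 21.

Assumption: the target is read as (4E,7R,9S) in the acyl chain, (1S,2R) in the amino alcohol and trans-(3S,4R) Me/OH on the ring; 2, 15 and (+)-Ipc2BOMe are bought enantiopure.

## Route

**Acid fragment**

Step 1
Reactants: 1 1-bromoheptane; 2 (S)-β-butyrolactone [(4S)-4-methyloxetan-2-one]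
Product: 4 (3S)-3-methyldecanoic acid, via heptylmagnesium bromide 3 (not isolated)
Conditions: Mg, THF, rt; then 2, CuBr·SMe2 (5 mol %), THF/Me2S, −30 → 0 °C; 1 M HCl
Reagents that add atoms: magnesium, [Mg] (found in intermediate 3 only)
Why: Copper-catalysed Grignard opening of a β-lactone is an SN2 attack at the β-carbon with inversion, so the (S)-lactone gives the (S)-3-methyl acid (heptyl replaces oxygen, the descriptor stays S), which is the later C9 centre.

Step 2
Reactants: 4 (3S)-3-methyldecanoic acid; 5 monomethyl malonate (3-methoxy-3-oxopropanoic acid)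
Product: 8 methyl (5S)-5-methyl-3-oxododecanoate, via acyl imidazolide 6 (not isolated), via magnesium malonate enolate 7 (not isolated)
Conditions: 4, CDI, THF, rt, 1 h; separately 5, i-PrMgCl (2 equiv), THF, 0 °C; combine, rt, 12 h; 1 M HCl
Reagents that add atoms: 1,1'-carbonyldiimidazole, O=C(n1ccnc1)n1ccnc1 (imidazolyl group of 6 only); isopropylmagnesium chloride, CC(C)[Mg]Cl (MgCl groups of 7 only)
Why: Masamune-type decarboxylative Claisen condensation, in which the malonate half-ester enolate is C-acylated and loses CO2 on acidification; the stereocentre is not touched.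

Step 3
Reactants: 8 methyl (5S)-5-methyl-3-oxododecanoate
Product: 9 methyl (3R,5S)-3-hydroxy-5-methyldodecanoate
Conditions: H2 (50 atm), RuCl2[(R)-BINAP] (0.5 mol %), MeOH, 50 °C
Reagents that add atoms: none
Why: Noyori asymmetric hydrogenation of a β-keto ester; the (R)-BINAP catalyst sets the (3R)-carbinol (later C7) under catalyst control, as it gives (R)-3-hydroxybutanoate from acetoacetate.

Step 4
Reactants: 9 methyl (3R,5S)-3-hydroxy-5-methyldodecanoate
Product: 10 methyl (3R,5S)-3-methoxy-5-methyldodecanoate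
Conditions: Me3OBF4, 1,8-bis(dimethylamino)naphthalene, CH2Cl2, 0 °C → rt
Reagents that add atoms: trimethyloxonium tetrafluoroborate, C[O+](C)C.F[B-](F)(F)F
Why: O-Methylation with an oxonium salt and a hindered amine base needs no alkoxide, so the β-hydroxy ester suffers neither retro-aldol cleavage nor β-elimination.

Step 5
Reactants: 10 methyl (3R,5S)-3-methoxy-5-methyldodecanoate
Product: 11 (3R,5S)-3-methoxy-5-methyldodecanal
Conditions: i-Bu2AlH (1.1 equiv), CH2Cl2, −78 °C; MeOH, aq. potassium sodium tartrate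
Reagents that add atoms: none
Why: Partial reduction of an ester with one equivalent of i-Bu2AlH at −78 °C stops at the aldehyde; the ether and both stereocentres are inert.

Step 6
Reactants: 11 (3R,5S)-3-methoxy-5-methyldodecanal
Product: 12 (3RS,5R,7S)-5-methoxy-7-methyltetradec-1-en-3-ol
Conditions: CH2=CHMgBr, THF, −78 → 0 °C; aq. NH4Cl
Reagents that add atoms: vinylmagnesium bromide, C=C[Mg]Br
Why: Grignard 1,2-addition to the aldehyde; the new carbinol centre forms as a mixture, which does not matter because it is destroyed in step 7.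

Step 7
Reactants: 12 (3RS,5R,7S)-5-methoxy-7-methyltetradec-1-en-3-ol
Product: 13 methyl (4E,7R,9S)-7-methoxy-9-methylhexadec-4-enoate
Conditions: MeC(OMe)3 (8 equiv), EtCO2H (0.1 equiv), xylene, 135 °C, MeOH distilled off
Reagents that add atoms: trimethyl orthoacetate, CC(OC)(OC)OC
Why: Johnson–Claisen orthoester rearrangement through a chair transition state with the chain equatorial gives the (E)-alkene (typically >95:5) and adds C1–C2.

Step 8
Reactants: 13 methyl (4E,7R,9S)-7-methoxy-9-methylhexadec-4-enoate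
Product: 14 (4E,7R,9S)-7-methoxy-9-methylhexadec-4-enoic acid
Conditions: LiOH·H2O, THF/MeOH/H2O, rt; 1 M HCl
Reagents that add atoms: lithium hydroxide, [Li+].[OH-]
Why: Saponification of an unhindered methyl ester; the skipped alkene cannot move into conjugation under these mild conditions.

**Serine fragment**

Step 9
Reactants: 15 O-methyl-D-serine [(2R)-2-amino-3-methoxypropanoic acid]
Product: 16 (2R)-2-[(tert-butoxycarbonyl)amino]-3-methoxypropanoic acid
Conditions: Boc2O, NaOH, dioxane/H2O, 0 °C → rt; 1 M HCl to pH 3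
Reagents that add atoms: di-tert-butyl dicarbonate, CC(C)(C)OC(=O)OC(=O)OC(C)(C)C
Why: Carbamate formation on the amine under Schotten–Baumann conditions; the chiral-pool centre (R) is untouched.

Step 10
Reactants: 16 (2R)-2-[(tert-butoxycarbonyl)amino]-3-methoxypropanoic acid
Product: 17 tert-butyl N-[(2R)-3-methoxy-1-[methoxy(methyl)amino]-1-oxopropan-2-yl]carbamate
Conditions: MeNH(OMe)·HCl, EDC·HCl, HOBt, N-methylmorpholine, CH2Cl2, 0 °C → rt
Reagents that add atoms: N,O-dimethylhydroxylamine hydrochloride, CNOC.Cl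
Why: Carbodiimide amide coupling; a urethane-protected amino acid does not racemise under these conditions.

**Ring and amine fragment**

Step 11
Reactants: 18 methyl isobutyrate; 19 methyl formate
Product: 21 methyl 2,2-dimethyl-3-oxopropanoate, via lithium ester enolate 20 (not isolated)
Conditions: LiN(i-Pr)2, THF, −78 °C; cannulate into HCO2Me (3 equiv), THF, −78 °C; AcOH
Reagents that add atoms: lithium diisopropylamide, CC(C)[N-]C(C)C.[Li+] (lithium of 20 only)
Why: Claisen-type C-formylation of an ester enolate; inverse addition into excess formate keeps the non-enolisable aldehyde from meeting unreacted enolate.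

Step 12
Reactants: 21 methyl 2,2-dimethyl-3-oxopropanoate; 22 cis-2-butene
Product: 26 methyl (3R,4S)-3-hydroxy-2,2,4-trimethylhex-5-enoate, via (Z)-crotylpotassium 23 (not isolated), via (Z)-crotyl-Ipc2B borane 24 (not isolated), via O-boryl adduct 25 (not isolated)
Conditions: 22, KOt-Bu, n-BuLi, THF, −78 → −45 °C (10 min) → −78 °C; (+)-Ipc2BOMe; BF3·OEt2; 21, −78 °C, 4 h; NaBO3·4H2O, THF/H2O, rt
Reagents that add atoms: potassium tert-butoxide, CC(C)(C)[O-].[K+] (potassium of 23 only); (+)-B-methoxydiisopinocampheylborane, COB([C@H]1C[C@H]2C[C@@H]([C@@H]1C)C2(C)C)[C@H]1C[C@H]2C[C@@H]([C@@H]1C)C2(C)C (Ipc2B group of 24 and 25 only)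
Why: Brown crotylboration: the (Z)-crotylborane reacts through a closed chair transition state to give the syn adduct, and the Ipc groups from (−)-α-pinene direct attack to the Re face, giving (3R,4S) (syn here corresponds to trans Me/OH on the later ring).

Step 13
Reactants: 26 methyl (3R,4S)-3-hydroxy-2,2,4-trimethylhex-5-enoate
Product: 27 methyl (3R,4S)-3-[tert-butyl(dimethyl)silyl]oxy-2,2,4-trimethylhex-5-enoate
Conditions: TBSOTf, 2,6-lutidine, CH2Cl2, −78 → 0 °C
Reagents that add atoms: tert-butyldimethylsilyl trifluoromethanesulfonate, CC(C)(C)[Si](C)(C)OS(=O)(=O)C(F)(F)F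
Why: Silyl triflate silylation is fast enough for this hindered secondary alcohol and blocks retro-aldol cleavage in the following basic steps.

Step 14
Reactants: 27 methyl (3R,4S)-3-[tert-butyl(dimethyl)silyl]oxy-2,2,4-trimethylhex-5-enoate
Product: 28 (3R,4S)-3-[tert-butyl(dimethyl)silyl]oxy-N-methoxy-N,2,2,4-tetramethylhex-5-enamide
Conditions: MeNH(OMe)·HCl (3 equiv), i-PrMgCl (6 equiv), THF, −20 → 0 °C; aq. NH4Cl
Reagents that add atoms: N,O-dimethylhydroxylamine hydrochloride, CNOC.Cl
Why: Aminolysis of the ester by the magnesium amide of N,O-dimethylhydroxylamine (Weinreb amide formation); the quaternary α-carbon cannot enolise.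

Step 15
Reactants: 28 (3R,4S)-3-[tert-butyl(dimethyl)silyl]oxy-N-methoxy-N,2,2,4-tetramethylhex-5-enamide
Product: 29 (5R,6S)-5-[tert-butyl(dimethyl)silyl]oxy-4,4,6-trimethylocta-1,7-dien-3-one
Conditions: CH2=CHMgBr (2.5 equiv), THF, 0 °C; poured into cold 1 M HCl
Reagents that add atoms: vinylmagnesium bromide, C=C[Mg]Br
Why: Weinreb ketone synthesis takes up exactly one equivalent of Grignard reagent; the acidic inverse quench keeps the liberated amine from adding to the vinyl ketone.

Step 16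
Reactants: 29 (5R,6S)-5-[tert-butyl(dimethyl)silyl]oxy-4,4,6-trimethylocta-1,7-dien-3-one
Product: 30 (4S,5R)-5-[tert-butyl(dimethyl)silyl]oxy-4,6,6-trimethylcyclohex-2-en-1-one
Conditions: second-generation Grubbs catalyst RuCl2(=CHPh)(PCy3)(H2IMes) (5 mol %), CH2Cl2 (0.005 M), 40 °C
Reagents that add atoms: none
Why: Ring-closing metathesis of the two terminal alkenes closes the six-membered enone with loss of ethene; neither stereocentre is involved.

Step 17
Reactants: 30 (4S,5R)-5-[tert-butyl(dimethyl)silyl]oxy-4,6,6-trimethylcyclohex-2-en-1-one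
Product: 31 (4S,5R)-5-[tert-butyl(dimethyl)silyl]oxy-2-iodo-4,6,6-trimethylcyclohex-2-en-1-one
Conditions: I2, pyridine/CH2Cl2 (1:1), 0 °C → rt; aq. Na2S2O3
Reagents that add atoms: iodine, II
Why: Johnson α-iodination of an enone (pyridine conjugate addition, iodination, elimination) puts iodine on C2 only, since C6 is quaternary.

Step 18
Reactants: 31 (4S,5R)-5-[tert-butyl(dimethyl)silyl]oxy-2-iodo-4,6,6-trimethylcyclohex-2-en-1-one
Product: 32 tert-butyl-[[(8S,9R)-6-iodo-8,10,10-trimethyl-1,4-dioxaspiro[4.5]dec-6-en-9-yl]oxy]-dimethylsilane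
Conditions: TMSOCH2CH2OTMS (3 equiv), TMSOTf (0.1 equiv), CH2Cl2, −78 → −20 °C; pyridine, aq. NaHCO3
Reagents that add atoms: 1,2-bis(trimethylsilyloxy)ethane, C[Si](C)(C)OCCO[Si](C)(C)C
Why: Noyori ketalisation under aprotic kinetic conditions masks the ketone without moving the double bond, epimerising C8 or cleaving the silyl ether.

Step 19
Reactants: 32 tert-butyl-[[(8S,9R)-6-iodo-8,10,10-trimethyl-1,4-dioxaspiro[4.5]dec-6-en-9-yl]oxy]-dimethylsilane; 17 tert-butyl N-[(2R)-3-methoxy-1-[methoxy(methyl)amino]-1-oxopropan-2-yl]carbamate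
Product: 35 tert-butyl N-[(2R)-1-[(8S,9R)-9-[tert-butyl(dimethyl)silyl]oxy-8,10,10-trimethyl-1,4-dioxaspiro[4.5]dec-6-en-6-yl]-3-methoxy-1-oxopropan-2-yl]carbamate, via vinyllithium 33 (not isolated), via N-magnesio Weinreb amide 34 (not isolated)
Conditions: 32, t-BuLi (2.05 equiv), Et2O, −78 °C; separately 17 (1.3 equiv), i-PrMgCl (1.3 equiv), THF, −20 °C; combine at −78 °C, → −20 °C; aq. NH4Cl
Reagents that add atoms: tert-butyllithium, [Li]C(C)(C)C (lithium of 33 only); isopropylmagnesium chloride, CC(C)[Mg]Cl (MgCl of 34 only)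
Why: Iodine–lithium exchange gives an α-keto vinyl anion equivalent that acylates on the Weinreb amide; prior N–H deprotonation saves the vinyllithium and shields the α-centre from enolisation.

Step 20
Reactants: 35 tert-butyl N-[(2R)-1-[(8S,9R)-9-[tert-butyl(dimethyl)silyl]oxy-8,10,10-trimethyl-1,4-dioxaspiro[4.5]dec-6-en-6-yl]-3-methoxy-1-oxopropan-2-yl]carbamate
Product: 36 tert-butyl N-[(1S,2R)-1-[(8S,9R)-9-[tert-butyl(dimethyl)silyl]oxy-8,10,10-trimethyl-1,4-dioxaspiro[4.5]dec-6-en-6-yl]-1-hydroxy-3-methoxypropan-2-yl]carbamate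
Conditions: LiAlH(Ot-Bu)3 (3 equiv), EtOH, −78 °C; aq. citric acid
Reagents that add atoms: none
Why: Chelation-controlled (Cram-chelate) 1,2-reduction of an N-Boc α-amino enone delivers hydride anti to the CH2OMe branch and gives the anti amino alcohol, (1S) next to the fixed (2R) centre.

Step 21
Reactants: 36 tert-butyl N-[(1S,2R)-1-[(8S,9R)-9-[tert-butyl(dimethyl)silyl]oxy-8,10,10-trimethyl-1,4-dioxaspiro[4.5]dec-6-en-6-yl]-1-hydroxy-3-methoxypropan-2-yl]carbamate
Product: 37 (4S,5R)-2-[(1S,2R)-2-amino-1-hydroxy-3-methoxypropyl]-5-hydroxy-4,6,6-trimethylcyclohex-2-en-1-one, trifluoroacetate salt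
Conditions: TFA/H2O (9:1), 0 °C → rt, 3 h; evaporate; MeOH, rt; evaporate
Reagents that add atoms: water, O; trifluoroacetic acid, OC(=O)C(F)(F)F
Why: One acidolysis removes the Boc group, hydrolyses the ketal and cleaves the silyl ether; the amine stays protonated, so it cannot add to the liberated enone.

Step 22
Reactants: 37 (4S,5R)-2-[(1S,2R)-2-amino-1-hydroxy-3-methoxypropyl]-5-hydroxy-4,6,6-trimethylcyclohex-2-en-1-one, trifluoroacetate salt; 14 (4E,7R,9S)-7-methoxy-9-methylhexadec-4-enoic acid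
Product: 38 (4E,7R,9S)-N-[(1S,2R)-1-hydroxy-1-[(3S,4R)-4-hydroxy-3,5,5-trimethyl-6-oxocyclohex-1-en-1-yl]-3-methoxypropan-2-yl]-7-methoxy-9-methylhexadec-4-enamide (CNP0168625.1)
Conditions: EDC·HCl, HOBt, i-Pr2NEt (2 equiv), CH2Cl2/DMF, 0 °C → rt
Reagents that add atoms: none
Why: Carbodiimide amide coupling; the primary amine is acylated far faster than the two hindered secondary alcohols, so no hydroxyl protection is needed.

## Compound list

1 | 1-bromoheptane | CCCCCCCBr | starting material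
2 | (S)-β-butyrolactone [(4S)-4-methyloxetan-2-one] | C[C@H]1CC(=O)O1 | starting material
3 | heptylmagnesium bromide | CCCCCCC[Mg]Br | intermediate
4 | (3S)-3-methyldecanoic acid | CCCCCCC[C@H](C)CC(=O)O | intermediate
5 | monomethyl malonate (3-methoxy-3-oxopropanoic acid) | COC(=O)CC(=O)O | starting material
6 | 1-[(3S)-3-methyldecanoyl]imidazole | CCCCCCC[C@H](C)CC(=O)n1ccnc1 | intermediate
7 | bis(chloromagnesium) enolate-carboxylate of monomethyl malonate | COC(O[Mg]Cl)=CC(=O)O[Mg]Cl | intermediate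
8 | methyl (5S)-5-methyl-3-oxododecanoate | CCCCCCC[C@H](C)CC(=O)CC(=O)OC | intermediate
9 | methyl (3R,5S)-3-hydroxy-5-methyldodecanoate | CCCCCCC[C@H](C)C[C@@H](O)CC(=O)OC | intermediate
10 | methyl (3R,5S)-3-methoxy-5-methyldodecanoate | CCCCCCC[C@H](C)C[C@@H](OC)CC(=O)OC | intermediate
11 | (3R,5S)-3-methoxy-5-methyldodecanal | CCCCCCC[C@H](C)C[C@@H](OC)CC=O | intermediate
12 | (3RS,5R,7S)-5-methoxy-7-methyltetradec-1-en-3-ol (C3 epimers) | CCCCCCC[C@H](C)C[C@@H](OC)CC(O)C=C | intermediate
13 | methyl (4E,7R,9S)-7-methoxy-9-methylhexadec-4-enoate | CCCCCCC[C@H](C)C[C@H](C/C=C/CCC(=O)OC)OC | intermediate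
14 | (4E,7R,9S)-7-methoxy-9-methylhexadec-4-enoic acid | CCCCCCC[C@H](C)C[C@H](C/C=C/CCC(=O)O)OC | intermediate
15 | O-methyl-D-serine | COC[C@@H](N)C(=O)O | starting material
16 | (2R)-2-[(tert-butoxycarbonyl)amino]-3-methoxypropanoic acid | COC[C@@H](NC(=O)OC(C)(C)C)C(=O)O | intermediate
17 | tert-butyl N-[(2R)-3-methoxy-1-[methoxy(methyl)amino]-1-oxopropan-2-yl]carbamate | COC[C@@H](NC(=O)OC(C)(C)C)C(=O)N(C)OC | intermediate
18 | methyl isobutyrate | COC(=O)C(C)C | starting material
19 | methyl formate | COC=O | starting material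
20 | lithium enolate of methyl isobutyrate | COC(O[Li])=C(C)C | intermediate
21 | methyl 2,2-dimethyl-3-oxopropanoate | COC(=O)C(C)(C)C=O | intermediate
22 | cis-2-butene | C/C=C\C | starting material
23 | (Z)-crotylpotassium | C/C=C\C[K] | intermediate
24 | (Z)-but-2-en-1-yl-diisopinocampheylborane, Ipc groups from (−)-α-pinene | C/C=C\CB([C@H]1C[C@H]2C[C@@H]([C@@H]1C)C2(C)C)[C@H]1C[C@H]2C[C@@H]([C@@H]1C)C2(C)C | intermediate
25 | O-(diisopinocampheylboryl) derivative of 26 | C=C[C@H](C)[C@@H](OB([C@H]1C[C@H]2C[C@@H]([C@@H]1C)C2(C)C)[C@H]1C[C@H]2C[C@@H]([C@@H]1C)C2(C)C)C(C)(C)C(=O)OC | intermediate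
26 | methyl (3R,4S)-3-hydroxy-2,2,4-trimethylhex-5-enoate | C=C[C@H](C)[C@@H](O)C(C)(C)C(=O)OC | intermediate
27 | methyl (3R,4S)-3-[tert-butyl(dimethyl)silyl]oxy-2,2,4-trimethylhex-5-enoate | C=C[C@H](C)[C@@H](O[Si](C)(C)C(C)(C)C)C(C)(C)C(=O)OC | intermediate
28 | (3R,4S)-3-[tert-butyl(dimethyl)silyl]oxy-N-methoxy-N,2,2,4-tetramethylhex-5-enamide | C=C[C@H](C)[C@@H](O[Si](C)(C)C(C)(C)C)C(C)(C)C(=O)N(C)OC | intermediate
29 | (5R,6S)-5-[tert-butyl(dimethyl)silyl]oxy-4,4,6-trimethylocta-1,7-dien-3-one | C=C[C@H](C)[C@@H](O[Si](C)(C)C(C)(C)C)C(C)(C)C(=O)C=C | intermediate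
30 | (4S,5R)-5-[tert-butyl(dimethyl)silyl]oxy-4,6,6-trimethylcyclohex-2-en-1-one | O=C1C=C[C@H](C)[C@@H](O[Si](C)(C)C(C)(C)C)C1(C)C | intermediate
31 | (4S,5R)-5-[tert-butyl(dimethyl)silyl]oxy-2-iodo-4,6,6-trimethylcyclohex-2-en-1-one | O=C1C(I)=C[C@H](C)[C@@H](O[Si](C)(C)C(C)(C)C)C1(C)C | intermediate
32 | tert-butyl-[[(8S,9R)-6-iodo-8,10,10-trimethyl-1,4-dioxaspiro[4.5]dec-6-en-9-yl]oxy]-dimethylsilane | IC1=C[C@H](C)[C@@H](O[Si](C)(C)C(C)(C)C)C(C)(C)C12OCCO2 | intermediate
33 | 6-lithio analogue of 32 (vinyllithium) | [Li]C1=C[C@H](C)[C@@H](O[Si](C)(C)C(C)(C)C)C(C)(C)C12OCCO2 | intermediate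
34 | N-chloromagnesio derivative of 17 | COC[C@@H](N([Mg]Cl)C(=O)OC(C)(C)C)C(=O)N(C)OC | intermediate
35 | tert-butyl N-[(2R)-1-[(8S,9R)-9-[tert-butyl(dimethyl)silyl]oxy-8,10,10-trimethyl-1,4-dioxaspiro[4.5]dec-6-en-6-yl]-3-methoxy-1-oxopropan-2-yl]carbamate | COC[C@@H](NC(=O)OC(C)(C)C)C(=O)C1=C[C@H](C)[C@@H](O[Si](C)(C)C(C)(C)C)C(C)(C)C12OCCO2 | intermediate
36 | tert-butyl N-[(1S,2R)-1-[(8S,9R)-9-[tert-butyl(dimethyl)silyl]oxy-8,10,10-trimethyl-1,4-dioxaspiro[4.5]dec-6-en-6-yl]-1-hydroxy-3-methoxypropan-2-yl]carbamate | COC[C@@H](NC(=O)OC(C)(C)C)[C@@H](O)C1=C[C@H](C)[C@@H](O[Si](C)(C)C(C)(C)C)C(C)(C)C12OCCO2 | intermediate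
37 | (4S,5R)-2-[(1S,2R)-2-amino-1-hydroxy-3-methoxypropyl]-5-hydroxy-4,6,6-trimethylcyclohex-2-en-1-one, trifluoroacetate salt | COC[C@@H]([NH3+])[C@@H](O)C1=C[C@H](C)[C@@H](O)C(C)(C)C1=O.[O-]C(=O)C(F)(F)F | intermediate
38 | (4E,7R,9S)-N-[(1S,2R)-1-hydroxy-1-[(3S,4R)-4-hydroxy-3,5,5-trimethyl-6-oxocyclohex-1-en-1-yl]-3-methoxypropan-2-yl]-7-methoxy-9-methylhexadec-4-enamide | CCCCCCC[C@H](C)C[C@H](C/C=C/CCC(=O)N[C@H](COC)[C@@H](O)C1=C[C@H](C)[C@@H](O)C(C)(C)C1=O)OC | target

## Step count and risks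

Total step count: 22.
Longest linear sequence: 12 steps (steps 11–22, from methyl isobutyrate 18 to 38). The acid branch is 8 steps (1–8) and the serine branch 2 steps (9–10).

Three steps most likely to fail:

Step 18, ketalisation of the crowded α-iodoenone 31. The carbonyl sits between a quaternary carbon and the iodo-bearing sp2 carbon and may not ketalise. The fallback drops the masking and the organolithium chemistry altogether. It sets out from 31 and uses 17. Weinreb amide 17 is reduced with LiAlH4 (THF, 0 °C) to tert-butyl N-[(2R)-1-methoxy-3-oxopropan-2-yl]carbamate F1. F1 is joined to the unmasked iodoenone 31 in a Nozaki–Hiyama–Kishi coupling (CrCl2 6 equiv, NiCl2 2 mol %, DMF, rt) to give tert-butyl N-[(1S,2R)-1-[(3S,4R)-4-[tert-butyl(dimethyl)silyl]oxy-3,5,5-trimethyl-6-oxocyclohex-1-en-1-yl]-1-hydroxy-3-methoxypropan-2-yl]carbamate F2. The anti isomer is expected to predominate only moderately (Felkin–Anh), so the syn epimer is removed by chromatography. TFA/H2O as in step 21 then brings the route back at 37. This path also bypasses steps 19 and 20.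

Step 14, conversion of the neopentyl-type ester 27 into the Weinreb amide. Acyl substitution next to a quaternary carbon and a silyloxy branch can stall. The fallback uses a redox sequence instead, setting out from 27. i-Bu2AlH (CH2Cl2, −78 °C) gives (3R,4S)-3-[tert-butyl(dimethyl)silyl]oxy-2,2,4-trimethylhex-5-enal F3. CH2=CHMgBr (THF, −78 °C) gives (3RS,5R,6S)-5-[tert-butyl(dimethyl)silyl]oxy-4,4,6-trimethylocta-1,7-dien-3-ol F4 as a carbinol mixture. Dess–Martin periodinane (CH2Cl2, rt) oxidises F4 and the route comes back at 29.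

Step 11, direct formylation of the ester enolate. The aldehyde product can be consumed by remaining enolate in an aldol reaction. The fallback sets out from 18 through its enolate 20. Quenching 20 with monomeric formaldehyde (from cracked paraformaldehyde, −78 → 0 °C) gives methyl 3-hydroxy-2,2-dimethylpropanoate F5. Swern oxidation ((COCl)2, DMSO, Et3N, CH2Cl2, −78 °C) then gives the aldehyde and the route comes back at 21.

## Further compounds

F1 | step 18 | tert-butyl N-[(2R)-1-methoxy-3-oxopropan-2-yl]carbamate | COC[C@@H](NC(=O)OC(C)(C)C)C=O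
F2 | step 18 | tert-butyl N-[(1S,2R)-1-[(3S,4R)-4-[tert-butyl(dimethyl)silyl]oxy-3,5,5-trimethyl-6-oxocyclohex-1-en-1-yl]-1-hydroxy-3-methoxypropan-2-yl]carbamate | COC[C@@H](NC(=O)OC(C)(C)C)[C@@H](O)C1=C[C@H](C)[C@@H](O[Si](C)(C)C(C)(C)C)C(C)(C)C1=O
F3 | step 14 | (3R,4S)-3-[tert-butyl(dimethyl)silyl]oxy-2,2,4-trimethylhex-5-enal | C=C[C@H](C)[C@@H](O[Si](C)(C)C(C)(C)C)C(C)(C)C=O
F4 | step 14 | (3RS,5R,6S)-5-[tert-butyl(dimethyl)silyl]oxy-4,4,6-trimethylocta-1,7-dien-3-ol | C=C[C@H](C)[C@@H](O[Si](C)(C)C(C)(C)C)C(C)(C)C(O)C=C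
F5 | step 11 | methyl 3-hydroxy-2,2-dimethylpropanoate | COC(=O)C(C)(C)CO
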